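**Plan**

- Retrosynthesis: after removal of two MOM ethers, both chromans are cut at C4–C4a and O1–C8a together (four bonds, both pyran rings). This leaves an achiral bis(aryl iodide) diarylmethane and two molecules of (S)-3-iodo-1-phenylpropan-1-ol. The CH2 bridge is traced back to a benzophenone, cut at the carbonyl–aryl bond of the C6-methyl ring.
- Forward: 2-iodo-4,6-dimethoxybenzoic acid and 5-iodo-1,3-dimethoxy-2-methylbenzene give a benzophenone by Friedel–Crafts acylation. Carbonyl-chelated cleavage of the two ortho OMe groups frees O7 on both rings and keeps both O5 methyl ethers. C=O is reduced to CH2, the phenols are protected as MOM ethers, one double palladium/norbornene annulation closes both pyran rings, and the MOM groups are removed.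
- Enabling feature: in each benzene ring the oxygen-bearing C8a can be an iodide lying between the substituted C8 (bridge carbon) and a free C4a–H. This is the ortho-blocked aryl iodide that lets a norbornene relay alkylate C4a and then close O1–C8a at the ipso carbon, fusing the O1–C2–C3–C4 unit onto the C4a–C8a edge.
- Stereochemistry: both C2 centres are bought as (S)-3-chloro-1-phenylpropan-1-ol. Only its O–H and C–halogen ends react, the C2–O bond is never broken, and the priority order O > Ph > CH2 is unchanged, so both centres are S in the target.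

Key step: step 10

Assumption: 1-iodo-3,5-dimethoxybenzene, 2,6-dimethoxytoluene and both enantiomers of 3-chloro-1-phenylpropan-1-ol are taken as commercial. Ring A is the benzene ring without C-methyl, ring B the C6-methyl ring; flavan locants are used for both.

**Route**

Step 1
Reactants: 1 1-iodo-3,5-dimethoxybenzene
Product: 3 2-iodo-4,6-dimethoxybenzaldehyde, via iminium chloride 2 (not isolated)
Conditions: POCl3, DMF, 0 °C to 90 °C; then H2O
Reagents that add atoms: N,N-dimethylformamide, CN(C)C=O (formyl carbon of 3 and the Me2N=CH unit of 2); water, O (carbonyl oxygen of 3); phosphoryl chloride, O=P(Cl)(Cl)Cl (chloride counter-ion of 2 only)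
Why: Vilsmeier–Haack formylation should attack the position para to one OMe and ortho to the other, next to iodine, in preference to the more crowded site between the two OMe groups, and the iminium salt is hydrolysed on work-up.

Step 2
Reactants: 3 2-iodo-4,6-dimethoxybenzaldehyde
Product: 4 2-iodo-4,6-dimethoxybenzoic acid
Conditions: NaClO2, NaH2PO4, 2-methylbut-2-ene, t-BuOH/H2O, rt
Reagents that add atoms: sodium chlorite, [Na+].[O-]Cl=O
Why: Pinnick oxidation should convert the hindered, electron-rich aldehyde to the acid without touching the aryl iodide, the alkene removing HOCl before it can chlorinate the ring.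

Step 3
Reactants: 5 2,6-dimethoxytoluene
Product: 6 2-(3,5-dimethoxy-4-methylphenyl)-4,4,5,5-tetramethyl-1,3,2-dioxaborolane
Conditions: [Ir(OMe)(cod)]2 (1.5 mol %), 4,4'-di-tert-butyl-2,2'-bipyridine (3 mol %), B2pin2 (1.0 equiv), cyclohexane, 80 °C
Reagents that add atoms: bis(pinacolato)diboron, CC1(C)OB(OC1(C)C)B1OC(C)(C)C(C)(C)O1
Why: Sterically controlled iridium-catalysed C–H borylation should functionalise the only C–H bond without an ortho substituent (para to the methyl group), a position that electrophilic substitution cannot reach.

Step 4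
Reactants: 6 2-(3,5-dimethoxy-4-methylphenyl)-4,4,5,5-tetramethyl-1,3,2-dioxaborolane
Product: 7 5-iodo-1,3-dimethoxy-2-methylbenzene
Conditions: CuI (10 mol %), 1,10-phenanthroline (20 mol %), KI (1.5 equiv), MeOH/H2O, air, 80 °C
Reagents that add atoms: potassium iodide, [K+].[I-]
Why: Copper-mediated iododeboronation (transmetalation of the aryl boronate to copper, then C–I bond formation under air) should place iodine regiospecifically at the carbon that carried boron.

Step 5
Reactants: 4 2-iodo-4,6-dimethoxybenzoic acid; 7 5-iodo-1,3-dimethoxy-2-methylbenzene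
Product: 9 (2-iodo-4,6-dimethoxyphenyl)(6-iodo-2,4-dimethoxy-3-methylphenyl)methanone, via mixed trifluoroacetic anhydride 8 (not isolated)
Conditions: (CF3CO)2O (3 equiv), CF3SO3H (20 mol %), CH2Cl2, 0 °C to rt
Reagents that add atoms: trifluoroacetic anhydride, O=C(OC(=O)C(F)(F)F)C(F)(F)F (its CF3CO group is carried only by intermediate 8 and is lost before 9)
Why: Friedel–Crafts acylation through the mixed anhydride should work because the 2,6-disubstituted acid ionises readily to a linear acylium ion and 7 offers only one kind of aromatic C–H (ortho to one OMe, para to the other), so a single regioisomer is possible.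

Step 6
Reactants: 9 (2-iodo-4,6-dimethoxyphenyl)(6-iodo-2,4-dimethoxy-3-methylphenyl)methanone
Product: 10 (2-hydroxy-6-iodo-4-methoxyphenyl)(2-hydroxy-6-iodo-4-methoxy-3-methylphenyl)methanone
Conditions: BCl3 (5 equiv), CH2Cl2, −78 °C to rt; then H2O
Reagents that add atoms: none
Why: Chelation-controlled ether cleavage should occur because BCl3 bound to the carbonyl oxygen delivers chloride only to the two OMe groups ortho to the ketone (six-membered boron chelates), sparing the two para OMe groups and so differentiating O7 from O5 on both rings at once.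

Step 7
Reactants: 10 (2-hydroxy-6-iodo-4-methoxyphenyl)(2-hydroxy-6-iodo-4-methoxy-3-methylphenyl)methanone
Product: 11 2-[(2-hydroxy-6-iodo-4-methoxyphenyl)methyl]-3-iodo-5-methoxy-6-methylphenol
Conditions: Et3SiH (5 equiv), CF3CO2H/CH2Cl2, 0 °C to 40 °C
Reagents that add atoms: none
Why: Ionic hydrogenation should reduce the ketone to the methylene bridge, since protonation gives a diaryl carbenium ion stabilised by four ortho/para oxygen donors that accepts hydride from the silane twice, while the aryl iodides (meta to all donors) are not protodeiodinated.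

Step 8
Reactants: 11 2-[(2-hydroxy-6-iodo-4-methoxyphenyl)methyl]-3-iodo-5-methoxy-6-methylphenol
Product: 12 1-iodo-2-{[2-iodo-4-methoxy-6-(methoxymethoxy)phenyl]methyl}-5-methoxy-3-(methoxymethoxy)-4-methylbenzene
Conditions: MOMCl (4 equiv), i-Pr2NEt (6 equiv), CH2Cl2, 0 °C to rt
Reagents that add atoms: chloromethyl methyl ether, COCCl
Why: Williamson-type O-alkylation should mask both phenols as base-stable acetals so that they can neither be O-alkylated by 14 nor bind palladium in step 10.

Step 9
Reactants: 13 (S)-3-chloro-1-phenylpropan-1-ol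
Product: 14 (S)-3-iodo-1-phenylpropan-1-ol
Conditions: NaI (3 equiv), acetone, reflux
Reagents that add atoms: sodium iodide, [Na+].[I-]
Why: Finkelstein exchange (SN2 at the primary carbon, driven by precipitation of NaCl) should give the more reactive primary iodide without touching the carbinol stereocentre.

Step 10
Reactants: 12 1-iodo-2-{[2-iodo-4-methoxy-6-(methoxymethoxy)phenyl]methyl}-5-methoxy-3-(methoxymethoxy)-4-methylbenzene; 14 (S)-3-iodo-1-phenylpropan-1-ol (two molecules are incorporated)
Product: 17 (2S)-5-methoxy-8-{[(2S)-5-methoxy-7-(methoxymethoxy)-6-methyl-2-phenylchroman-8-yl]methyl}-7-(methoxymethoxy)-2-phenylchromane, via ring A mono-annulated iodide 15 (not isolated), via ring B mono-annulated iodide 16 (not isolated)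
Conditions: 14 (3 equiv), Pd(OAc)2 (20 mol %), 2-dicyclohexylphosphino-2',6'-diisopropoxybiphenyl (40 mol %), norbornene (2 equiv), Cs2CO3 (6 equiv), 1,4-dioxane, 100 °C
Reagents that add atoms: none
Why: Proposed new method: on each ring, oxidative addition of the C8a–I bond to zerovalent palladium, syn-exo carbopalladation of norbornene and carbonate-assisted palladation of C4a–H should give an aryl–norbornyl palladacycle of divalent palladium, which takes up the primary C–I bond of 14 by SN2-type oxidative addition to tetravalent palladium and forges C4–C4a by reductive elimination; with C8 and C4a both substituted, norbornene is then extruded by β-carbon elimination and the C8a–Pd bond is captured by the tethered secondary alkoxide. The closest known reaction types are the Catellani ortho-alkylation with primary alkyl iodides, the palladium/norbornene annulation of aryl iodides with epoxides to 2,3-dihydrobenzofurans and with bromoalkylamines to indolines and tetrahydroquinolines, and the intramolecular Buchwald–Hartwig etherification of secondary alcohols; the untested element is a γ-iodo alcohol as the C,O-partner, one carbon longer, giving a chroman. Each of the two pyran rings closes by aryl C–O reductive elimination from a seven-membered aryl-palladium alkoxide, a formal [4+2] annulation of the O1–C2–C3–C4 unit onto the C4a–C8a edge. No stereocentre is created: both C2 centres are carried in from 14 with their C–O bonds intact, so the S configuration should be retained. Site selectivity is secured by the bridge carbon at C8, which blocks one ortho position of each iodide so that only C4a–H can be palladated and norbornene must leave after a single alkylation; the MOM ethers exclude phenol O-alkylation, and the bulky electron-rich biarylphosphine is chosen to favour C–O reductive elimination over β-hydride elimination of the palladium alkoxide.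

Step 11
Reactants: 17 (2S)-5-methoxy-8-{[(2S)-5-methoxy-7-(methoxymethoxy)-6-methyl-2-phenylchroman-8-yl]methyl}-7-(methoxymethoxy)-2-phenylchromane
Product: 18 (2S)-8-{[(2S)-7-hydroxy-5-methoxy-6-methyl-2-phenylchroman-8-yl]methyl}-5-methoxy-2-phenylchroman-7-ol (CNP0114750.1)
Conditions: HCl (2 M aq), MeOH/THF, 40 °C
Reagents that add atoms: none
Why: Acid-catalysed acetal exchange with methanol should remove both MOM groups under conditions too mild to ionise the C2–O1 benzylic ether (no donor on the phenyl ring) or to cleave the diarylmethane.

**Compound list**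

1 | 1-iodo-3,5-dimethoxybenzene | COc1cc(I)cc(OC)c1 | starting material
2 | N-(2-iodo-4,6-dimethoxybenzylidene)-N-methylmethanaminium chloride | COc1cc(I)c(C=[N+](C)C)c(OC)c1.[Cl-] | intermediate
3 | 2-iodo-4,6-dimethoxybenzaldehyde | COc1cc(I)c(C=O)c(OC)c1 | intermediate
4 | 2-iodo-4,6-dimethoxybenzoic acid | COc1cc(I)c(C(=O)O)c(OC)c1 | intermediate
5 | 2,6-dimethoxytoluene | COc1cccc(OC)c1C | starting material
6 | 2-(3,5-dimethoxy-4-methylphenyl)-4,4,5,5-tetramethyl-1,3,2-dioxaborolane | COc1cc(B2OC(C)(C)C(C)(C)O2)cc(OC)c1C | intermediate
7 | 5-iodo-1,3-dimethoxy-2-methylbenzene | COc1cc(I)cc(OC)c1C | intermediate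
8 | 2-iodo-4,6-dimethoxybenzoic trifluoroacetic anhydride | COc1cc(I)c(C(=O)OC(=O)C(F)(F)F)c(OC)c1 | intermediate
9 | (2-iodo-4,6-dimethoxyphenyl)(6-iodo-2,4-dimethoxy-3-methylphenyl)methanone | COc1cc(I)c(C(=O)c2c(I)cc(OC)c(C)c2OC)c(OC)c1 | intermediate
10 | (2-hydroxy-6-iodo-4-methoxyphenyl)(2-hydroxy-6-iodo-4-methoxy-3-methylphenyl)methanone | COc1cc(O)c(C(=O)c2c(I)cc(OC)c(C)c2O)c(I)c1 | intermediate
11 | 2-[(2-hydroxy-6-iodo-4-methoxyphenyl)methyl]-3-iodo-5-methoxy-6-methylphenol | COc1cc(O)c(Cc2c(I)cc(OC)c(C)c2O)c(I)c1 | intermediate
12 | 1-iodo-2-{[2-iodo-4-methoxy-6-(methoxymethoxy)phenyl]methyl}-5-methoxy-3-(methoxymethoxy)-4-methylbenzene | COCOc1cc(OC)cc(I)c1Cc1c(I)cc(OC)c(C)c1OCOC | intermediate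
13 | (S)-3-chloro-1-phenylpropan-1-ol | O[C@@H](CCCl)c1ccccc1 | starting material
14 | (S)-3-iodo-1-phenylpropan-1-ol | O[C@@H](CCI)c1ccccc1 | intermediate
15 | (2S)-8-{[6-iodo-4-methoxy-2-(methoxymethoxy)-3-methylphenyl]methyl}-5-methoxy-7-(methoxymethoxy)-2-phenylchromane | COCOc1cc(OC)c2CC[C@@H](c3ccccc3)Oc2c1Cc1c(I)cc(OC)c(C)c1OCOC | intermediate
16 | (2S)-8-{[2-iodo-4-methoxy-6-(methoxymethoxy)phenyl]methyl}-5-methoxy-7-(methoxymethoxy)-6-methyl-2-phenylchromane | COCOc1cc(OC)cc(I)c1Cc1c(OCOC)c(C)c(OC)c2CC[C@@H](c3ccccc3)Oc12 | intermediate
17 | (2S)-5-methoxy-8-{[(2S)-5-methoxy-7-(methoxymethoxy)-6-methyl-2-phenylchroman-8-yl]methyl}-7-(methoxymethoxy)-2-phenylchromane | COCOc1cc(OC)c2CC[C@@H](c3ccccc3)Oc2c1Cc1c(OCOC)c(C)c(OC)c2CC[C@@H](c3ccccc3)Oc12 | intermediate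
18 | (2S)-8-{[(2S)-7-hydroxy-5-methoxy-6-methyl-2-phenylchroman-8-yl]methyl}-5-methoxy-2-phenylchroman-7-ol (CNP0114750.1) | COc1cc(O)c(Cc2c(O)c(C)c(OC)c3c2O[C@H](c2ccccc2)CC3)c2c1CC[C@@H](c1ccccc1)O2 | target

**Count and risks**

Total step count: 11. Longest linear sequence: 8 steps (steps 1, 2, 5, 6, 7, 8, 10, 11; compounds 1 → 3 → 4 → 9 → 10 → 11 → 12 → 17 → 18).

Steps most likely to fail:

1. Step 10 (proposed new method). Three processes may compete with the annulation. β-Hydride elimination of the aryl-palladium alkoxide would reduce the ipso carbon or erode the enantiomeric purity by reversible dehydrogenation. Base-induced closure of 14 would give the oxetane. Palladium-mediated biaryl coupling of the two C8a carbons across the methylene bridge may outrun the second annulation. The fallback sets out from 12 and uses known chemistry only. Palladium-catalysed hydroxylation of both aryl iodides (Pd2(dba)3, 2-di-tert-butylphosphino-2',4',6'-triisopropylbiphenyl, KOH, dioxane/H2O) should give 2-{[2-hydroxy-4-methoxy-6-(methoxymethoxy)phenyl]methyl}-5-methoxy-3-(methoxymethoxy)-4-methylphenol F1. A double Mitsunobu etherification with commercial (R)-3-chloro-1-phenylpropan-1-ol (O[C@H](CCCl)c1ccccc1; PPh3, DIAD, THF) should form both O1–C2 bonds with inversion and give the bis[(S)-3-chloro-1-phenylpropyl] ether F2. Exhaustive bromination of the three free aromatic positions (NBS, 3 equiv, MeCN, 0 °C) should give the tribromide F3. Parham cycloalkylation (t-BuLi, THF, −78 °C to rt, then MeOH) should close both C4–C4a bonds onto the primary chlorides, while the third aryllithium at C6 of ring A is simply protonated. The fallback comes back to the route at 17.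

2. Step 5. Steric congestion in forming a tetra-ortho-substituted benzophenone may slow the acylation so that trifluoroacetylation of 7, acid-induced deacylation or iodine migration takes over. The fallback sets out from 3. Reduction with NaBH4 in MeOH should give (2-iodo-4,6-dimethoxyphenyl)methanol F4. Friedel–Crafts benzylation of an excess of 7 (BF3·OEt2 cat., CH2Cl2, 0 °C) should give 1-iodo-2-[(2-iodo-4,6-dimethoxyphenyl)methyl]-3,5-dimethoxy-4-methylbenzene F5, the bond being made at the less demanding benzyl-cation oxidation level. Benzylic oxidation of the electron-rich diarylmethane (DDQ, aqueous dioxane) should then return the ketone. The fallback comes back to the route at 9.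

3. Step 6. Cleavage of the second ortho ether may stall once the first boron chelate ties up the carbonyl group, or the para ethers may be cleaved as well. The fallback sets out from 9 and replaces selective cleavage by selective re-alkylation. Exhaustive demethylation (BBr3, CH2Cl2, −78 °C to rt) should give (2,4-dihydroxy-6-iodophenyl)(2,4-dihydroxy-6-iodo-3-methylphenyl)methanone F6. Methylation with dimethyl sulfate (2 equiv, K2CO3, acetone) should take place only at the two para hydroxyls, because the two ortho hydroxyls are hydrogen-bonded to the carbonyl oxygen. The fallback comes back to the route at 10.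

**Further compounds**

F1 | step 10 | 2-{[2-hydroxy-4-methoxy-6-(methoxymethoxy)phenyl]methyl}-5-methoxy-3-(methoxymethoxy)-4-methylphenol | COCOc1cc(OC)cc(O)c1Cc1c(O)cc(OC)c(C)c1OCOC
F2 | step 10 | bis[(S)-3-chloro-1-phenylpropyl] ether of F1 | COCOc1cc(OC)cc(O[C@@H](CCCl)c2ccccc2)c1Cc1c(O[C@@H](CCCl)c2ccccc2)cc(OC)c(C)c1OCOC
F3 | step 10 | tribromide of F2 (bromine at C4a and C6 of ring A and at C4a of ring B) | COCOc1c(Br)c(OC)c(Br)c(O[C@@H](CCCl)c2ccccc2)c1Cc1c(O[C@@H](CCCl)c2ccccc2)c(Br)c(OC)c(C)c1OCOC
F4 | step 5 | (2-iodo-4,6-dimethoxyphenyl)methanol | COc1cc(I)c(CO)c(OC)c1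
F5 | step 5 | 1-iodo-2-[(2-iodo-4,6-dimethoxyphenyl)methyl]-3,5-dimethoxy-4-methylbenzene | COc1cc(I)c(Cc2c(I)cc(OC)c(C)c2OC)c(OC)c1
F6 | step 6 | (2,4-dihydroxy-6-iodophenyl)(2,4-dihydroxy-6-iodo-3-methylphenyl)methanone | Oc1cc(O)c(C(=O)c2c(I)cc(O)c(C)c2O)c(I)c1
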